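**Retrosynthetic overview** (isoflavan numbering: O1, C2, C3, C4, C4a, C5–C8, C8a; ring A = benzo ring, ring B = tetramethoxyphenyl, ring C = pyran)
- (3S)-Isoflavan ⇐ cis-(3S,4S)-isoflavan-4-ol (hydrogenolysis of C4–O and O-benzyl) ⇐ 7-benzyloxyisoflavone (transfer hydrogenation with dynamic kinetic resolution sets C3) ⇐ 7-fluoroisoflavone (SNAr at C7).
- Ring C of the 7-fluoroisoflavone is cut at C3–C4 and at O1–C8a. Both cuts lead back to one acyclic enol ester, (Z)-ArB–CH=CH–O–C(=O)–ArA (ArA = 2,4-difluoro-3-methoxyphenyl), in which the future C4 is parked on the future O1.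
- Enabling feature: C4 hangs on C4a, the ring A carbon next to C8a, and O1–C2–C3 is an enolate triad. With C4 raised to a carbonyl it is both the acyl electrophile for C3 and the ortho activator that lets O1 displace fluoride at C8a. The same C4=O lies para to C7, so it later admits O7, makes C3–H labile for the resolution, and finally leaves as a benzylic C–O bond para to O7.
- The enol ester comes from a terminal aryl alkyne (ring B) and 2,4-difluoro-3-methoxybenzoic acid (ring A) by Ru-catalysed addition. Rings A and B are bought; ring C is the only ring formed (step 4).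

Key step: step 4

Assumption: 1,2,3,4-tetramethoxybenzene and 2,4-difluoro-3-methoxybenzoic acid are taken as catalogue chemicals.

Step 1
Reactants: 1 1,2,3,4-tetramethoxybenzene
Product: 2 2,3,4,5-tetramethoxybenzaldehyde
Conditions: n-BuLi, TMEDA, THF, 0 °C; DMF, 0 °C → rt; then H2O
Reagents that add atoms: N,N-dimethylformamide, CN(C)C=O
Why: Directed ortho-metalation, in which a terminal methoxy group guides n-BuLi/TMEDA to one of the two equivalent free ring positions and the aryllithium is formylated by DMF.

Step 2
Reactants: 2 2,3,4,5-tetramethoxybenzaldehyde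
Product: 3 1-ethynyl-2,3,4,5-tetramethoxybenzene
Conditions: dimethyl (1-diazo-2-oxopropyl)phosphonate, K2CO3, MeOH, rt
Reagents that add atoms: dimethyl (1-diazo-2-oxopropyl)phosphonate, COP(=O)(OC)C(=[N+]=[N-])C(C)=O
Why: Seyferth–Gilbert homologation in the Ohira–Bestmann form, which should turn a non-enolisable benzaldehyde into the terminal alkyne through an alkylidene carbene 1,2-hydrogen shift under mild carbonate conditions.

Step 3
Reactants: 3 1-ethynyl-2,3,4,5-tetramethoxybenzene, 4 2,4-difluoro-3-methoxybenzoic acid
Product: 5 (Z)-2-(2,3,4,5-tetramethoxyphenyl)ethenyl 2,4-difluoro-3-methoxybenzoate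
Conditions: Ru(2-methylallyl)2(dppb) (2 mol %; dppb = 1,4-bis(diphenylphosphino)butane), toluene, 60 °C
Reagents that add atoms: none
Why: Anti-Markovnikov hydro-acyloxylation of a terminal aryl alkyne through a ruthenium vinylidene, where carboxylate attack on the vinylidene alpha-carbon should give the (Z)-enol ester without need of the sensitive arylacetaldehyde or an acid chloride.

Step 4
Reactants: 5 (Z)-2-(2,3,4,5-tetramethoxyphenyl)ethenyl 2,4-difluoro-3-methoxybenzoate
Product: 8 7-fluoro-8-methoxy-3-(2,3,4,5-tetramethoxyphenyl)-4H-chromen-4-one, via acylpyridinium enolate ion pair 6 (not isolated), via formyl ketone enol 7 (not isolated)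
Conditions: 4-pyrrolidinopyridine (20 mol %), Cs2CO3 (2.2 equiv), 4 Å MS, MeCN, 25 → 70 °C
Reagents that add atoms: none
Why: Proposed new method: 4-pyrrolidinopyridine should add to the electron-poor ester carbonyl of 5 and expel the aryl-conjugated enolate as ion pair 6, which recombines at carbon (C3–C4 bond), and deprotonation of the acidic formyl ketone 7 by Cs2CO3 drains the O-acyl/C-acyl equilibrium to the carbon side. The closest known reaction types are, for the first bond, the Steglich and Black O-to-C acyl transfers, the cyanide-catalysed enol ester to triketone rearrangement and the C-acylation of enolates by acylpyridinium ion pairs, and, for the second bond, the carbonate-mediated closure of 2-fluoroaroyl enols and enaminones to chromones and quinolones (Grohe–Heitzer type); new is the aldehyde-derived enol ester as substrate and the coupling of both events in one flask. The oxygen released by the shift is the atom that then attacks C8a, so ring C closes by a 6-endo-trig addition–elimination (SNAr) whose Meisenheimer charge is carried by the just-formed C4 ketone ortho to C8a–F. No stereocentre is created; the step delivers the planar C2=C3–C4=O unit from which step 6 sets C3. It needs C- over O-acylation, secured thermodynamically by enolate formation from 7, and C8a–F over C7–F, secured by the tether because only the ortho fluorine lies within a six-membered transition state, while the second fluorine raises the electrophilicity of the ester carbonyl and of C8a.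

Step 5
Reactants: 8 7-fluoro-8-methoxy-3-(2,3,4,5-tetramethoxyphenyl)-4H-chromen-4-one
Product: 9 7-(benzyloxy)-8-methoxy-3-(2,3,4,5-tetramethoxyphenyl)-4H-chromen-4-one
Conditions: BnOH (1.5 equiv), Cs2CO3, DMF, 60 °C
Reagents that add atoms: benzyl alcohol, OCc1ccccc1
Why: SNAr, because the remaining fluorine sits para to the C4 carbonyl (a vinylogous acyl fluoride) and should be displaced by benzyl oxide, whereas addition at C2 of the pyranone is reversible.

Step 6
Reactants: 9 7-(benzyloxy)-8-methoxy-3-(2,3,4,5-tetramethoxyphenyl)-4H-chromen-4-one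
Product: 11 (3S,4S)-7-(benzyloxy)-8-methoxy-3-(2,3,4,5-tetramethoxyphenyl)chroman-4-ol, via racemising isoflavanone 10 (not isolated)
Conditions: RuCl[(S,S)-TsDPEN](p-cymene) (3 mol %), HCO2H/Et3N (5:2), EtOAc, 40 °C
Reagents that add atoms: none
Why: Noyori–Ikariya asymmetric transfer hydrogenation cascade, in which Ru–H first reduces C2=C3 in the conjugate sense, 10 racemises at C3 through its enol under Et3N, and the (S,S)-catalyst fixes the C4 face by the ring A/η6-arene CH–π contact and takes only the C3 epimer whose aryl group points away from the incoming hydride, so that dynamic kinetic resolution should give the cis-(3S,4S)-alcohol.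

Step 7
Reactants: 11 (3S,4S)-7-(benzyloxy)-8-methoxy-3-(2,3,4,5-tetramethoxyphenyl)chroman-4-ol
Product: 13 (3S)-8-methoxy-3-(2,3,4,5-tetramethoxyphenyl)chroman-7-ol (target), via debenzylated chromane-4,7-diol 12 (not isolated)
Conditions: H2 (1 atm), Pd(OH)2/C, EtOH/AcOH (10:1), 25–40 °C
Reagents that add atoms: none
Why: Catalytic hydrogenolysis, in which the O-benzyl group should fall first and the C4–O bond, benzylic and para to the freed 7-OH, is then cleaved under mild acid while C3 is not touched and keeps its S configuration.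

**Compound list**
1 | 1,2,3,4-tetramethoxybenzene | COc1ccc(OC)c(OC)c1OC | starting material
2 | 2,3,4,5-tetramethoxybenzaldehyde | COc1cc(C=O)c(OC)c(OC)c1OC | intermediate
3 | 1-ethynyl-2,3,4,5-tetramethoxybenzene | C#Cc1cc(OC)c(OC)c(OC)c1OC | intermediate
4 | 2,4-difluoro-3-methoxybenzoic acid | COc1c(F)ccc(C(=O)O)c1F | starting material
5 | (Z)-2-(2,3,4,5-tetramethoxyphenyl)ethenyl 2,4-difluoro-3-methoxybenzoate | COc1cc(/C=C\OC(=O)c2ccc(F)c(OC)c2F)c(OC)c(OC)c1OC | intermediate
6 | 1-(2,4-difluoro-3-methoxybenzoyl)-4-(pyrrolidin-1-yl)pyridinium (Z)-2-(2,3,4,5-tetramethoxyphenyl)ethenolate, ion pair, not isolated | COc1c(F)ccc(C(=O)[n+]2ccc(N3CCCC3)cc2)c1F.[O-]/C=C\c1cc(OC)c(OC)c(OC)c1OC | intermediate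
7 | (Z)-1-(2,4-difluoro-3-methoxyphenyl)-3-hydroxy-2-(2,3,4,5-tetramethoxyphenyl)prop-2-en-1-one, enol of the formyl ketone, present as its cesium enolate, not isolated | O/C=C(\C(=O)c1ccc(F)c(OC)c1F)c1cc(OC)c(OC)c(OC)c1OC | intermediate
8 | 7-fluoro-8-methoxy-3-(2,3,4,5-tetramethoxyphenyl)-4H-chromen-4-one | COc1cc(-c2coc3c(OC)c(F)ccc3c2=O)c(OC)c(OC)c1OC | intermediate
9 | 7-(benzyloxy)-8-methoxy-3-(2,3,4,5-tetramethoxyphenyl)-4H-chromen-4-one | COc1cc(-c2coc3c(OC)c(OCc4ccccc4)ccc3c2=O)c(OC)c(OC)c1OC | intermediate
10 | 7-(benzyloxy)-8-methoxy-3-(2,3,4,5-tetramethoxyphenyl)chroman-4-one, racemic and configurationally labile at C3, not isolated | COc1cc(C2COc3c(OC)c(OCc4ccccc4)ccc3C2=O)c(OC)c(OC)c1OC | intermediate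
11 | (3S,4S)-7-(benzyloxy)-8-methoxy-3-(2,3,4,5-tetramethoxyphenyl)chroman-4-ol (cis) | COc1cc([C@H]2COc3c(ccc(OCc4ccccc4)c3OC)[C@H]2O)c(OC)c(OC)c1OC | intermediate
12 | (3S,4S)-8-methoxy-3-(2,3,4,5-tetramethoxyphenyl)chromane-4,7-diol, not isolated | COc1cc([C@H]2COc3c(ccc(O)c3OC)[C@H]2O)c(OC)c(OC)c1OC | intermediate
13 | (3S)-8-methoxy-3-(2,3,4,5-tetramethoxyphenyl)chroman-7-ol | COc1cc([C@H]2COc3c(ccc(O)c3OC)C2)c(OC)c(OC)c1OC | target

Total step count: 7. Longest linear sequence: 7 steps (1 → 13; 4 enters at step 3 as bought).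

**Steps most likely to fail**

1. Step 4 (proposed method).
 - What may go wrong: the ion pair may return only to oxygen, so that no net shift occurs. Traces of water may cleave the ester. The free enolate may condense with itself. The nucleophilic catalyst may deformylate the C-acylated intermediate before ring closure.
 - Fallback (known chemistry, stepwise enamine acylation): it sets out from 3 and 4 and comes back at 8. Hydroboration of 3 with dicyclohexylborane and oxidation with NaBO3 gives 2-(2,3,4,5-tetramethoxyphenyl)acetaldehyde F1. Morpholine and MgSO4 turn this into (E)-4-[2-(2,3,4,5-tetramethoxyphenyl)ethenyl]morpholine F2. Compound 4 is converted with (COCl)2 and catalytic DMF into 2,4-difluoro-3-methoxybenzoyl chloride F3. Stork acylation of F2 with F3 (Et3N, toluene) gives the morpholino enaminone F4. Aqueous HCl/THF hydrolyses F4 to 7, now isolated, and K2CO3 in DMF at 80 °C closes 7 to 8.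

2. Step 7.
 - What may go wrong: acid-assisted ionisation at C4 may be followed by loss of the C3 proton and re-hydrogenation, which would erode the enantiomeric purity. The C4 cation may be captured by the neighbouring 2'-methoxy oxygen. The C4–O cleavage may stall after debenzylation.
 - Fallback (radical instead of surface or ionic C–O cleavage): it sets out from 11 and comes back at 13. NaH, CS2 and MeI give the S-methyl xanthate of the C4 alcohol F5. Barton–McCombie reduction (Bu3SnH, AIBN, toluene, 80 °C) passes through a C4 radical that cannot touch C3 and gives (3S)-7-(benzyloxy)-8-methoxy-3-(2,3,4,5-tetramethoxyphenyl)chroman F6. Neutral hydrogenolysis (H2, Pd/C, EtOAc) then gives 13.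

3. Step 5.
 - What may go wrong: the hard alkoxide may attack C2 of the pyranone, followed by ring opening and deformylation by adventitious water. The displacement next to the 8-methoxy group may also be sluggish.
 - Fallback (phenol first, alkylation second): it sets out from 8 and comes back at 9. (E)-Benzaldoxime and K2CO3 in DMSO, a weakly basic alpha-effect nucleophile, displace fluoride to give the O-aryl oxime F7. F7 fragments in the same flask by base-induced elimination to 7-hydroxy-8-methoxy-3-(2,3,4,5-tetramethoxyphenyl)-4H-chromen-4-one F8. Williamson benzylation (BnBr, K2CO3, acetone) gives 9.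

**Further compounds**
F1 | step 4 | 2-(2,3,4,5-tetramethoxyphenyl)acetaldehyde | COc1cc(CC=O)c(OC)c(OC)c1OC
F2 | step 4 | (E)-4-[2-(2,3,4,5-tetramethoxyphenyl)ethenyl]morpholine | COc1cc(/C=C/N2CCOCC2)c(OC)c(OC)c1OC
F3 | step 4 | 2,4-difluoro-3-methoxybenzoyl chloride | COc1c(F)ccc(C(=O)Cl)c1F
F4 | step 4 | (E)-1-(2,4-difluoro-3-methoxyphenyl)-3-(morpholin-4-yl)-2-(2,3,4,5-tetramethoxyphenyl)prop-2-en-1-one | O=C(c1ccc(F)c(OC)c1F)/C(=C/N1CCOCC1)c1cc(OC)c(OC)c(OC)c1OC
F5 | step 7 | O-[(3S,4S)-7-(benzyloxy)-8-methoxy-3-(2,3,4,5-tetramethoxyphenyl)chroman-4-yl] S-methyl dithiocarbonate | COc1cc([C@H]2COc3c(ccc(OCc4ccccc4)c3OC)[C@H]2OC(=S)SC)c(OC)c(OC)c1OC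
F6 | step 7 | (3S)-7-(benzyloxy)-8-methoxy-3-(2,3,4,5-tetramethoxyphenyl)chroman | COc1cc([C@H]2COc3c(ccc(OCc4ccccc4)c3OC)C2)c(OC)c(OC)c1OC
F7 | step 5 | (E)-benzaldehyde O-[8-methoxy-4-oxo-3-(2,3,4,5-tetramethoxyphenyl)-4H-chromen-7-yl]oxime | COc1cc(-c2coc3c(OC)c(O/N=C/c4ccccc4)ccc3c2=O)c(OC)c(OC)c1OC
F8 | step 5 | 7-hydroxy-8-methoxy-3-(2,3,4,5-tetramethoxyphenyl)-4H-chromen-4-one | COc1cc(-c2coc3c(OC)c(O)ccc3c2=O)c(OC)c(OC)c1OC
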